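Start from the late readings of the two earlier runs. At 20.0 min the noon run still has substrate ahead of target, 54.5 % against 45.2 %. At 20.0 min the winter run has target ahead, 74.5 % against 25.1 %. Somewhere between those two loadings the lead changes hands. You must choose the next charge, and you want target ahead at the end.

| setting | noon | winter | Tuesday's | Sunday's |
|---|---|---|---|---|
| substrate | 0.050 M | 0.050 M | 0.050 M | 0.050 M |
| coupling partner | 0.95 equiv | 0.95 equiv | 0.950 equiv | 0.950 equiv |
| free catalyst | 0.52 mol% | 1.1 mol% | 0.41 mol% | 0.82 mol% |
| remark | run made earlier | run made earlier |  |  |
| time |  |  | 20 min | 20 min |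

| run | time / min | target / % | substrate / % | catalyst intermediate C / % | catalyst intermediate B / % |
|---|---|---|---|---|---|
| noon | 1.00 | 0.6 | 96.6 | 0.1 | 1.4 |
| noon | 3.00 | 6.2 | 92.7 | 2.3 | 0.4 |
| noon | 6.00 | 13.9 | 84.1 | 0 | 0.4 |
| noon | 8.00 | 20.0 | 77.4 | 0 | 0 |
| noon | 12.0 | 28.7 | 70.6 | 0.8 | 1.5 |
| noon | 15.0 | 36.1 | 62.8 | 0.1 | 0.4 |
| noon | 20.0 | 45.2 | 54.5 | 0 | 0 |
| winter | 1.00 | 5.8 | 92.7 | 1.0 | 1.2 |
| winter | 3.00 | 16.0 | 83.3 | 0.3 | 0 |
| winter | 6.00 | 30.6 | 67.8 | 0.3 | 0 |
| winter | 8.00 | 41.6 | 59.7 | 0 | 0.1 |
| winter | 12.0 | 55.2 | 44.9 | 1.2 | 0 |
| winter | 15.0 | 64.4 | 36.0 | 1.1 | 0 |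
| winter | 20.0 | 74.5 | 25.1 | 0.7 | 0.5 |

(standard deviation of a reading: 1 percentage point)

1. which of these there is most of at the end, counted by the substrate in it, Tuesday's (catalyst intermediate B / substrate / catalyst intermediate C / target)
2. which of these there is most of at the end, counted by the substrate in it, Sunday's (catalyst intermediate B / substrate / catalyst intermediate C / target)
3. final amount of the leader among these, as a percentage of the substrate charged, in Tuesday's
4. final amount of the leader among these, as a percentage of the substrate charged, in Sunday's



Here is my own reckoning. In the noon run, substrate and target add up to 99.7 % at the end, so take target as the charge less the substrate. Now count halvings: the natural log of one over the fraction of substrate left, divided by the natural log of 2. This treats the fall as pseudo-first-order. The noon run made 0.876 halvings and the winter run 1.99.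

Divide each loading by its halvings. The noon run gives 0.59 mol% and the winter run 0.55 mol%, and their mean is 0.57 mol%. Call this the crossing loading: my estimate of the loading that pays for one halving in 20.0 min at 0.050 M of substrate and 0.950 equiv of coupling partner, the point where substrate and target stand equal.

Tuesday's loading lies below both readings, and Sunday's lies above both. By this count Tuesday's flask should get 0.716 halvings, which would leave 60.9 % substrate. By the same count Sunday's flask should get 1.43 halvings, which would leave 37.1 % substrate and so 62.9 % target. So charge Sunday's loading, and leave substrate, coupling partner and time as they are.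

The forecast, holding that “Rate is about proportional to catalyst”, names substrate for Tuesday's at 62 % and target for Sunday's at 61 %, close to my figures but not the same.

Tuesday's flask ends with substrate leading at 62.2 %, and Sunday's flask ends with target leading at 63.4 %.

    catalyst intermediate A → catalyst intermediate B (k = 72.3 /min)
    catalyst intermediate C → free catalyst + target (k = 16.8 /min)
    coupling partner + catalyst intermediate B → catalyst intermediate C (k = 3430 /M/min)
    substrate + free catalyst ⇌ catalyst intermediate A (K = 14.3 /M, k = 230 /M/min)
    2 catalyst intermediate A → spent catalyst (k = 96.4 /M/min)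
    coupling partner → decomposed reagent (k = 0.0203 /min)

Sunday's flask has target in the lead because of its loading: at Tuesday's loading it holds 37.6 % target against 63.4 %. Its end counts 1.46 halvings, which puts the crossing loading at 0.56 mol%. That value belongs to 0.050 M of substrate. A neighbour of Tuesday's charged with 0.20 M keeps the 0.41 mol% loading and ends with 34 % substrate. That is 1.57 halvings and a crossing loading of 0.26 mol% for that charge, below its own loading, and target leads that flask at 66.0 %.

(The readings are simulated for an exercise, noise included.)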